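Slowness is where I start, since your hunch that more charge gives more target needs time that the clock may not allow.

the same everywhere: enzyme 13 µM
- zeta: starting material 0.041 M; run made earlier
- beta: starting material 0.16 M; run made earlier
- violet: starting material 0.060 M; time 40 min
- grey: starting material 0.080 M; time 40 min
- red: starting material 0.12 M; time 40 min
- teal: starting material 0.20 M; time 40 min

| run | time / min | target / % |
|---|---|---|
| zeta | 2.50 | 22.1 |
| zeta | 8.00 | 61.0 |
| zeta | 12.0 | 78.8 |
| zeta | 20.0 | 91.5 |
| zeta | 30.0 | 93.5 |
| beta | 6.00 | 10.0 |
| beta | 12.0 | 18.5 |
| beta | 15.0 | 23.0 |
| beta | 25.0 | 38.8 |
| beta | 30.0 | 48.7 |

(standard deviation of a reading: 0.3 percentage points)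

1. [target] at the end for violet, grey, red, teal, in this order
2. how that number moves from the first to the last of them (falls, then rises / falls all the way / hardly changes / rises, then falls / rises all the way)

- the numbers in the tables scatter by 0.3 percentage points (one standard deviation)
- "hardly changes" means that all values lie within two and a half points (for a concentration: within two and a half percent of the largest)

The beta run makes target at a mean 2.60 mM min⁻¹ over 30.0 min, so in 40 min that pace gives 0.104 M, like a tank filled through a fixed pipe; I call this the reach, and it is a rough estimate and not a bound, since the pace in the beta run moves as the run goes on. The zeta run levels off near 93.5%, and I read its shortfall as a loss whose share grows in step with charge, 1.59 M⁻¹; that is my assumption, since a single run can't show it. A finished flask then holds the charge less that share. I call the charge at which this finished amount meets the reach the crossing, 0.131 M. In my reckoning, a flask below it finishes in time, and a flask above it is still working when the clock stops.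

So violet should give 0.0543 M, grey 0.0699 M and red, charged below the crossing, 0.0972 M. Teal is charged above it, and the opening pace is lower in the beta run, 2.67 mM min⁻¹, than in the zeta run, 3.62 mM min⁻¹, which looks like substrate inhibition. Carrying that fall on in a straight line to teal's charge, I get 0.0910 M, lower than red. My answer is that the target rises, then falls.

The forecast gives 0.0564 M, 0.075 M, 0.107 M and 0.092 M, higher than mine at red, with the shape rises, then falls, and says “Teal is still held back by inhibition”.

The flasks give 0.0539 M, 0.0680 M, 0.0889 M and 0.0856 M, so the target rises, then falls, and the row turns at 0.16 M, above my crossing.

    starting material + enzyme → target + enzyme, rate k1*[starting material]*[enzyme]/(1 + ([starting material]/Km1) + ([starting material]/Ksi1)^2) (35.0 mM, 0.0550 M, k = 19000 M⁻¹ min⁻¹)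
    starting material + target → side product (k = 0.270 M⁻¹ min⁻¹)

In red, charged below the crossing of 0.131 M, the enzyme's step and the step in which starting material meets target ran side by side, and at 40.0 min 0.44% of the starting material was left, with target at 74.1% and side product, which counts as two in every percentage, at 25.5%. In teal, charged above it, both steps were still running at 40.0 min, with target at 42.8%, side product at 40.9% and 16% of the starting material still there.

The runs come from a simulation for an exercise; the scatter is artificial.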